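**Strategy.** Ring A is disconnected through its carbon skeleton and not at its crowded C1–O bond: C1 with its hydroxylated neighbours C2 and C6 comes from an aryloxymalonate, and C3–C4–C5 from a 3-oxoglutarate. The step exploits the 1,3,5-arrangement of the hydroxyls on C2, C4 and C6 of ring A, with the ether carbon C1 flanked by C2–OH and C6–OH. Rings C, E and G also bear three hydroxyls, but vicinal ones. One double Claisen condensation forms C2–C3 and C5–C6, closes ring A and aromatises it. Its precursor is the dimethyl malonate ether of the permethylated hexamer BCDEFG phenol, assembled from one dimer aldehyde used three times.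

Key step: step 9

Remark (assumption): rings are lettered A (2,4,6-trihydroxyphenyl end) to G (3,4,5-trihydroxyphenyl end). The target has no stereocentre; the sp3 carbons of the transient intermediates 16 and 17 are configurationally labile and are written without configuration.

Design remarks:
- Every inter-ring oxygen comes from one phenol and one aryl halide, since two phenols cannot be joined. A formyl group serves as the latent phenol of rings B, D and F and keeps its ring out of the iodination.
- Dimethyl chloromalonate is used for the ether at C1, because bromomalonates can transfer bromine to electron-rich phenoxides.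
- The oxoglutarate carries tert-butyl esters. They cannot act as acyl donors in step 9, and they fall off in the same BBr3 operation that cleaves the methyl ethers. No alkaline saponification of an oxidation-prone phloroglucinol is then needed.

**Route**

Step 1
Reactants: 1 3,4,5-trimethoxyphenol; 2 4-bromo-3,5-dimethoxybenzaldehyde
Product: 3 dimer aldehyde 3,5-dimethoxy-4-(3,4,5-trimethoxyphenoxy)benzaldehyde
Conditions: CuI (10 mol %), picolinic acid (20 mol %), K3PO4, DMSO, 90 °C, argon
Reagents that add atoms: none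
Why: Ullmann-type diaryl ether synthesis, in which the para-formyl group activates the bromide flanked by two methoxy groups towards the picolinate complex of monovalent copper and the phenol has two free ortho positions.

Step 2
Reactants: 3 dimer aldehyde
Product: 5 dimer phenol 3,5-dimethoxy-4-(3,4,5-trimethoxyphenoxy)phenol, via dimer aryl formate 4 (not isolated)
Conditions: mCPBA, CH2Cl2, 0 °C → rt; aq. NaHCO3 wash; then K2CO3 (cat.), MeOH, rt
Reagents that add atoms: 3-chloroperoxybenzoic acid (mCPBA), O=C(OO)c1cccc(Cl)c1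
Why: Baeyer–Villiger (Dakin-type) oxidation, in which the aryl group carrying a para-aryloxy donor should migrate in preference to hydride and the formate is then methanolysed under mild base.

Step 3
Reactants: 3 dimer aldehyde
Product: 6 iodo dimer aldehyde 4-(2-iodo-3,4,5-trimethoxyphenoxy)-3,5-dimethoxybenzaldehyde
Conditions: NIS (1.05 equiv), TFA (cat.), MeCN, 0 °C → rt, dark
Reagents that add atoms: N-iodosuccinimide, O=C1CCC(=O)N1I
Why: Electrophilic aromatic iodination, which should take place on the trimethoxyphenoxy ring at C2 (equivalent to C6; ortho to the ether oxygen and to OMe, para to OMe) because the other ring is deactivated by its formyl group.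

Step 4
Reactants: 5 dimer phenol; 6 iodo dimer aldehyde
Product: 7 tetramer aldehyde DEFG 4-{2-[3,5-dimethoxy-4-(3,4,5-trimethoxyphenoxy)phenoxy]-3,4,5-trimethoxyphenoxy}-3,5-dimethoxybenzaldehyde
Conditions: CuI (20 mol %), picolinic acid (40 mol %), K3PO4, DMSO, 100 °C, argon
Reagents that add atoms: none
Why: Ullmann-type coupling of an unhindered, electron-rich phenol with an aryl iodide, where the iodide (chosen over the bromide) and the picolinic acid ligand answer the di-ortho substitution of the halide.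

Step 5
Reactants: 7 tetramer aldehyde DEFG
Product: 9 tetramer phenol DEFG (7 with OH in place of CHO on ring D), via tetramer aryl formate 8 (not isolated)
Conditions: mCPBA, CH2Cl2, 0 °C → rt; aq. NaHCO3 wash; then K2CO3 (cat.), MeOH/THF, rt
Reagents that add atoms: 3-chloroperoxybenzoic acid (mCPBA), O=C(OO)c1cccc(Cl)c1
Why: Same Baeyer–Villiger oxidation as in step 2; only ring D bears a carbonyl group, and the ether rings should not be attacked by the peracid at this temperature.

Step 6
Reactants: 9 tetramer phenol DEFG; 6 iodo dimer aldehyde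
Product: 10 hexamer aldehyde BCDEFG (9 extended through its ring D oxygen by ring C, a 3,4,5-trimethoxy-1,2-phenylene unit, and ring B, a 4-formyl-2,6-dimethoxyphenyl unit)
Conditions: CuI (20 mol %), picolinic acid (40 mol %), K3PO4, DMSO, 100 °C, argon
Reagents that add atoms: none
Why: Same Ullmann-type C–O coupling as in step 4, again between a phenol with free ortho positions and the hindered aryl iodide.

Step 7
Reactants: 10 hexamer aldehyde BCDEFG
Product: 12 hexamer phenol BCDEFG (OH on C1 of ring B), via hexamer aryl formate 11 (not isolated)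
Conditions: mCPBA, CH2Cl2, 0 °C → rt; aq. NaHCO3 wash; then K2CO3 (cat.), MeOH/THF, rt
Reagents that add atoms: 3-chloroperoxybenzoic acid (mCPBA), O=C(OO)c1cccc(Cl)c1
Why: Baeyer–Villiger oxidation as in steps 2 and 5, with migration of ring B assisted by its para-aryloxy group.

Step 8
Reactants: 12 hexamer phenol BCDEFG; 13 dimethyl 2-chloropropanedioate (dimethyl chloromalonate)
Product: 14 dimethyl 2-(hexamer BCDEFG oxy)propanedioate
Conditions: K2CO3, acetone, 55 °C
Reagents that add atoms: none
Why: Williamson etherification (SN2) of an unhindered phenoxide with a doubly activated secondary chloride, which makes the future C1–O bond of ring A while C1 is still tetrahedral.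

Step 9
Reactants: 14 dimethyl 2-(hexamer BCDEFG oxy)propanedioate; 15 di-tert-butyl 3-oxopentanedioate
Product: 18 di-tert-butyl 2,4,6-trihydroxy-5-(hexamer BCDEFG oxy)benzene-1,3-dicarboxylate, via open-chain C-acylation adduct 16 (not isolated), via cyclohexane-1,3,5-trione tautomer 17 (not isolated)
Conditions: 15 (3 equiv), NaH (3 equiv), THF, 0 °C → rt; then 14, THF/toluene, 80–100 °C with removal of MeOH; cold dilute aq. HCl
Reagents that add atoms: none
Why: Proposed new method: the sodium enolate of 15 attacks one methyl ester of 14 (Claisen C-acylation, C2–C3), the second ketone-flanked methylene is then deprotonated and attacks the remaining methyl ester (C5–C6), and trione 17 enolises to the arene, which is held as its phenolate; the closest known reaction type is the alkoxide-mediated condensation of simple malonic esters with 3-oxoglutaric esters (and the self-condensation of sodiomalonate) to phloroglucinol carboxylates, which has not been shown for a malonate bearing an aryloxy group on its central carbon. Ring A closes by a 6-exo-trig acyl substitution of the Dieckmann type. No stereocentre is formed, and the sp3 centres of 16 and 17 disappear on enolisation. The step needs C- over O-acylation: O-acylation to a 4-hydroxy-2-pyranone is reversible under alkoxide whereas the aromatic phenolate is the thermodynamic sink, the tert-butyl esters of 15 cannot serve as acyl donors so only the methyl esters of 14 are transferred, and the mirror symmetry of both partners leaves no regiochemical choice. The excess of the enolate of 15 is meant to offset its aldol-type self-condensation and the partial deprotonation of 14 at its central carbon.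

Step 10
Reactants: 18 di-tert-butyl 2,4,6-trihydroxy-5-(hexamer BCDEFG oxy)benzene-1,3-dicarboxylate
Product: 21 target heptamer CNP0292517.0, via heptamer diacid 19 (not isolated), via heptamer monoacid 20 (not isolated)
Conditions: BBr3 (large excess), CH2Cl2, −78 °C → rt; volatiles removed in vacuo; then H2O, 50 °C, argon
Reagents that add atoms: none
Why: BBr3 cleaves the fifteen aryl methyl ethers (bromide attack at methyl) and both tert-butyl esters (ionisation) without touching diaryl ethers, and the freed 2,4,6-trihydroxyisophthalic acid unit should lose CO2 twice by ipso-protonation (protodecarboxylation) in warm acidic water.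

**Compound list**

1 | 3,4,5-trimethoxyphenol | COc1cc(O)cc(OC)c1OC | starting material
2 | 4-bromo-3,5-dimethoxybenzaldehyde | COc1cc(C=O)cc(OC)c1Br | starting material
3 | dimer aldehyde, 3,5-dimethoxy-4-(3,4,5-trimethoxyphenoxy)benzaldehyde | COc1cc(C=O)cc(OC)c1Oc1cc(OC)c(OC)c(OC)c1 | intermediate
4 | dimer aryl formate, 3,5-dimethoxy-4-(3,4,5-trimethoxyphenoxy)phenyl formate (not isolated) | COc1cc(OC=O)cc(OC)c1Oc1cc(OC)c(OC)c(OC)c1 | intermediate
5 | dimer phenol, 3,5-dimethoxy-4-(3,4,5-trimethoxyphenoxy)phenol | COc1cc(O)cc(OC)c1Oc1cc(OC)c(OC)c(OC)c1 | intermediate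
6 | iodo dimer aldehyde, 4-(2-iodo-3,4,5-trimethoxyphenoxy)-3,5-dimethoxybenzaldehyde | COc1cc(C=O)cc(OC)c1Oc1cc(OC)c(OC)c(OC)c1I | intermediate
7 | tetramer aldehyde DEFG | COc1cc(C=O)cc(OC)c1Oc1cc(OC)c(OC)c(OC)c1Oc1cc(OC)c(Oc2cc(OC)c(OC)c(OC)c2)c(OC)c1 | intermediate
8 | tetramer aryl formate DEFG (not isolated) | COc1cc(OC=O)cc(OC)c1Oc1cc(OC)c(OC)c(OC)c1Oc1cc(OC)c(Oc2cc(OC)c(OC)c(OC)c2)c(OC)c1 | intermediate
9 | tetramer phenol DEFG | COc1cc(O)cc(OC)c1Oc1cc(OC)c(OC)c(OC)c1Oc1cc(OC)c(Oc2cc(OC)c(OC)c(OC)c2)c(OC)c1 | intermediate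
10 | hexamer aldehyde BCDEFG | COc1cc(C=O)cc(OC)c1Oc1cc(OC)c(OC)c(OC)c1Oc1cc(OC)c(Oc2cc(OC)c(OC)c(OC)c2Oc2cc(OC)c(Oc3cc(OC)c(OC)c(OC)c3)c(OC)c2)c(OC)c1 | intermediate
11 | hexamer aryl formate BCDEFG (not isolated) | COc1cc(OC=O)cc(OC)c1Oc1cc(OC)c(OC)c(OC)c1Oc1cc(OC)c(Oc2cc(OC)c(OC)c(OC)c2Oc2cc(OC)c(Oc3cc(OC)c(OC)c(OC)c3)c(OC)c2)c(OC)c1 | intermediate
12 | hexamer phenol BCDEFG | Oc1cc(OC)c(Oc2cc(OC)c(OC)c(OC)c2Oc2cc(OC)c(Oc3cc(OC)c(OC)c(OC)c3Oc3cc(OC)c(Oc4cc(OC)c(OC)c(OC)c4)c(OC)c3)c(OC)c2)c(OC)c1 | intermediate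
13 | dimethyl 2-chloropropanedioate | COC(=O)C(Cl)C(=O)OC | starting material
14 | dimethyl 2-(hexamer BCDEFG oxy)propanedioate | COC(=O)C(Oc1cc(OC)c(Oc2cc(OC)c(OC)c(OC)c2Oc2cc(OC)c(Oc3cc(OC)c(OC)c(OC)c3Oc3cc(OC)c(Oc4cc(OC)c(OC)c(OC)c4)c(OC)c3)c(OC)c2)c(OC)c1)C(=O)OC | intermediate
15 | di-tert-butyl 3-oxopentanedioate | CC(C)(C)OC(=O)CC(=O)CC(=O)OC(C)(C)C | starting material
16 | open-chain C-acylation adduct (not isolated) | COC(=O)C(Oc1cc(OC)c(Oc2cc(OC)c(OC)c(OC)c2Oc2cc(OC)c(Oc3cc(OC)c(OC)c(OC)c3Oc3cc(OC)c(Oc4cc(OC)c(OC)c(OC)c4)c(OC)c3)c(OC)c2)c(OC)c1)C(=O)C(C(=O)OC(C)(C)C)C(=O)CC(=O)OC(C)(C)C | intermediate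
17 | cyclohexane-1,3,5-trione tautomer of 18 (not isolated) | CC(C)(C)OC(=O)C1C(=O)C(C(=O)OC(C)(C)C)C(=O)C(Oc2cc(OC)c(Oc3cc(OC)c(OC)c(OC)c3Oc3cc(OC)c(Oc4cc(OC)c(OC)c(OC)c4Oc4cc(OC)c(Oc5cc(OC)c(OC)c(OC)c5)c(OC)c4)c(OC)c3)c(OC)c2)C1=O | intermediate
18 | di-tert-butyl 2,4,6-trihydroxy-5-(hexamer BCDEFG oxy)benzene-1,3-dicarboxylate | CC(C)(C)OC(=O)c1c(O)c(C(=O)OC(C)(C)C)c(O)c(Oc2cc(OC)c(Oc3cc(OC)c(OC)c(OC)c3Oc3cc(OC)c(Oc4cc(OC)c(OC)c(OC)c4Oc4cc(OC)c(Oc5cc(OC)c(OC)c(OC)c5)c(OC)c4)c(OC)c3)c(OC)c2)c1O | intermediate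
19 | heptamer diacid, fully demethylated, ring A 1,3-dicarboxylic acid (not isolated) | OC(=O)c1c(O)c(C(=O)O)c(O)c(Oc2cc(O)c(Oc3cc(O)c(O)c(O)c3Oc3cc(O)c(Oc4cc(O)c(O)c(O)c4Oc4cc(O)c(Oc5cc(O)c(O)c(O)c5)c(O)c4)c(O)c3)c(O)c2)c1O | intermediate
20 | heptamer monoacid (not isolated) | OC(=O)c1c(O)cc(O)c(Oc2cc(O)c(Oc3cc(O)c(O)c(O)c3Oc3cc(O)c(Oc4cc(O)c(O)c(O)c4Oc4cc(O)c(Oc5cc(O)c(O)c(O)c5)c(O)c4)c(O)c3)c(O)c2)c1O | intermediate
21 | CNP0292517.0 | Oc1cc(O)c(Oc2cc(O)c(Oc3cc(O)c(O)c(O)c3Oc3cc(O)c(Oc4cc(O)c(O)c(O)c4Oc4cc(O)c(Oc5cc(O)c(O)c(O)c5)c(O)c4)c(O)c3)c(O)c2)c(O)c1 | target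

**Step count**

Total steps: 10. Longest linear sequence: 9 steps (steps 1, 2, 4, 5, 6, 7, 8, 9, 10); step 3 is a one-step branch from 3 whose product 6 enters at steps 4 and 6.

**Steps most likely to fail**

1. Step 9 (the labelled step). The malonate 14 may be deprotonated at its central carbon and so be withdrawn as an acyl donor, so that intermolecular acylation stalls while 15 consumes itself by aldol-type self-condensation. Fallback with known chemistry, setting out from 12 and returning at 21: 12 is coupled with commercial 2-iodo-1,3,5-trimethoxybenzene (COc1cc(OC)c(I)c(OC)c1) under the CuI/picolinic acid/K3PO4 conditions of step 4 to give the octadecamethyl ether of the target F1. Exhaustive demethylation of F1 with BBr3 in CH2Cl2 then gives 21. Ring A is thus brought in ready-made by an Ullmann coupling and not built.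

2. Step 4. Oxidative addition at the di-ortho-substituted, electron-rich iodide may be slow, so that protodeiodination and aryloxide exchange at the formyl-activated ring compete with coupling. Fallback, setting out from 5 and returning at 7: 5 is coupled (CuI, picolinic acid, K3PO4, DMSO, 90 °C) with commercial 2-bromo-3,4,5-trimethoxybenzaldehyde (COc1cc(C=O)c(Br)c(OC)c1OC), whose bromide is activated by the ortho formyl group, to give the trimer aldehyde F2. Baeyer–Villiger oxidation with mCPBA gives the trimer aryl formate F3, which is methanolysed (K2CO3 cat., MeOH) to the trimer phenol F4. Coupling of F4 with 2 as in step 1 gives 7. Rings are then added one at a time as activated bromides, at the cost of more steps.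

3. Step 10. Ether cleavage may stop short at some of the fifteen sites, tert-butyl cations may alkylate the electron-rich rings, and the free polyphenol may oxidise during the warm aqueous stage. Fallback, setting out from 18 and returning at 21: acidolysis with TFA and Et3SiH in CH2Cl2 removes both tert-butyl groups without a Lewis acid and gives the pentadecamethyl heptamer diacid F5. On gentle warming F5 loses CO2 through the pentadecamethyl heptamer monoacid F6 to the pentadecamethyl heptamer with free ring A triol F7, which is purified. F7 is demethylated with BBr3 and the crude polyphenol is acetylated at once (Ac2O, pyridine) to the octadecaacetate of the target F8, which can be chromatographed and resubmitted if partly methylated material remains. Acidic methanolysis of F8 (HCl, MeOH, argon) releases 21.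

**Further compounds**

F1 | step 9 | octadecamethyl ether of the target (2,4,6-trimethoxyphenyl ether of 12) | COc1cc(OC)c(Oc2cc(OC)c(Oc3cc(OC)c(OC)c(OC)c3Oc3cc(OC)c(Oc4cc(OC)c(OC)c(OC)c4Oc4cc(OC)c(Oc5cc(OC)c(OC)c(OC)c5)c(OC)c4)c(OC)c3)c(OC)c2)c(OC)c1
F2 | step 4 | trimer aldehyde, 2-[3,5-dimethoxy-4-(3,4,5-trimethoxyphenoxy)phenoxy]-3,4,5-trimethoxybenzaldehyde | COc1cc(C=O)c(Oc2cc(OC)c(Oc3cc(OC)c(OC)c(OC)c3)c(OC)c2)c(OC)c1OC
F3 | step 4 | trimer aryl formate | COc1cc(OC=O)c(Oc2cc(OC)c(Oc3cc(OC)c(OC)c(OC)c3)c(OC)c2)c(OC)c1OC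
F4 | step 4 | trimer phenol, 2-[3,5-dimethoxy-4-(3,4,5-trimethoxyphenoxy)phenoxy]-3,4,5-trimethoxyphenol | COc1cc(O)c(Oc2cc(OC)c(Oc3cc(OC)c(OC)c(OC)c3)c(OC)c2)c(OC)c1OC
F5 | step 10 | pentadecamethyl heptamer diacid | OC(=O)c1c(O)c(C(=O)O)c(O)c(Oc2cc(OC)c(Oc3cc(OC)c(OC)c(OC)c3Oc3cc(OC)c(Oc4cc(OC)c(OC)c(OC)c4Oc4cc(OC)c(Oc5cc(OC)c(OC)c(OC)c5)c(OC)c4)c(OC)c3)c(OC)c2)c1O
F6 | step 10 | pentadecamethyl heptamer monoacid | OC(=O)c1c(O)cc(O)c(Oc2cc(OC)c(Oc3cc(OC)c(OC)c(OC)c3Oc3cc(OC)c(Oc4cc(OC)c(OC)c(OC)c4Oc4cc(OC)c(Oc5cc(OC)c(OC)c(OC)c5)c(OC)c4)c(OC)c3)c(OC)c2)c1O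
F7 | step 10 | pentadecamethyl heptamer with free ring A triol | Oc1cc(O)c(Oc2cc(OC)c(Oc3cc(OC)c(OC)c(OC)c3Oc3cc(OC)c(Oc4cc(OC)c(OC)c(OC)c4Oc4cc(OC)c(Oc5cc(OC)c(OC)c(OC)c5)c(OC)c4)c(OC)c3)c(OC)c2)c(O)c1
F8 | step 10 | octadecaacetate of the target | CC(=O)Oc1cc(OC(C)=O)c(Oc2cc(OC(C)=O)c(Oc3cc(OC(C)=O)c(OC(C)=O)c(OC(C)=O)c3Oc3cc(OC(C)=O)c(Oc4cc(OC(C)=O)c(OC(C)=O)c(OC(C)=O)c4Oc4cc(OC(C)=O)c(Oc5cc(OC(C)=O)c(OC(C)=O)c(OC(C)=O)c5)c(OC(C)=O)c4)c(OC(C)=O)c3)c(OC(C)=O)c2)c(OC(C)=O)c1
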